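**Retrosynthetic overview**
1. 19 ⇐ 18 (desilylation) ⇐ 17: the C14–O bond and the ring-cis C1=C10 olefin come from a 1,3-hydroxyl transposition of a 1-hydroxy-10(14)-methylidene macrocycle (key step).
2. 17 ⇐ 16: C1–C10 by Nozaki–Hiyama–Kishi closure; the ten-membered carbocycle is formed second.
3. 16 ⇐ 13 + 14: C8–O by Mitsunobu inversion with methacrylic acid; 13 ⇐ 10 + 12: C7–C8 by zinc allylation.
4. 10 ⇐ 8 ⇐ 5 + 6: the butyrolactone is formed first, by iridium-catalysed 2-(alkoxycarbonyl)allylation, which sets C6.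
5. 5 ⇐ 3 ⇐ 1: C4 is set by an enantioselective Baeyer–Villiger C–O insertion into a 4-substituted cyclohexanone.

Assumption: locants follow germacrane numbering (ring C1–C10, lactone carbons C11–C13, C14 on C10, C15 on C4); TBDPS = tert-butyl(diphenyl)silyl; compounds 1, 6, 11 and 14 are taken as cheap catalogue chemicals.

**Route**

Step 1
Reactants: 1 4-(hydroxymethyl)cyclohexan-1-one
Product: 2 4-{[TBDPS]oxymethyl}cyclohexan-1-one
Conditions: TBDPSCl, imidazole, DMF, 0 °C to rt
Reagents that add atoms: tert-butyl(chloro)diphenylsilane CC(C)(C)[Si](Cl)(c1ccccc1)c1ccccc1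
Why: Imidazole-promoted O-silylation masks the future C15 hydroxyl with a group that survives peracid, hydride, bromine, mild acid, CrCl2 and perrhenate.

Step 2
Reactants: 2 4-{[TBDPS]oxymethyl}cyclohexan-1-one
Product: 3 (5S)-5-{[TBDPS]oxymethyl}oxepan-2-one
Conditions: Sc(OTf)3 (5 mol%), chiral N,N'-dioxide ligand (5 mol%, antipode chosen for 5S), mCPBA, EtOAc, −20 °C
Reagents that add atoms: mCPBA (3-chloroperoxybenzoic acid) OOC(=O)c1cccc(Cl)c1
Why: Catalytic enantioselective Baeyer–Villiger desymmetrisation, in which the chiral scandium complex lets only one of the two enantiotopic α-carbons migrate in the Criegee adduct, so the new C–O bond sets C4 as (S).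

Step 3
Reactants: 3 (5S)-5-{[TBDPS]oxymethyl}oxepan-2-one
Product: 5 (3S)-3-{[TBDPS]oxymethyl}-5-(1,3-dioxolan-2-yl)pentan-1-ol, via lactol 4 (not isolated)
Conditions: i-Bu2AlH, CH2Cl2, −78 °C, aqueous potassium sodium tartrate work-up; then ethylene glycol, PPTS, PhH, 80 °C (Dean–Stark)
Reagents that add atoms: ethylene glycol OCCO
Why: Half-reduction of the lactone to the lactol followed by acid-catalysed acetalisation, where the five-membered dioxolane is preferred over the seven-membered mixed acetal, masks the C1 aldehyde and frees the C6 hydroxyl.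

Step 4
Reactants: 5 (3S)-3-{[TBDPS]oxymethyl}-5-(1,3-dioxolan-2-yl)pentan-1-ol; 6 methyl 2-(acetoxymethyl)prop-2-enoate
Product: 8 (5R)-5-[(2S)-2-{[TBDPS]oxymethyl}-4-(1,3-dioxolan-2-yl)butyl]-3-methylideneoxolan-2-one, via hydroxy ester 7 (not isolated)
Conditions: [Ir(cod)Cl]2 (2.5 mol%), (S)-SEGPHOS (5 mol%, antipode chosen for 6R), 4-cyano-3-nitrobenzoic acid (10 mol%), Cs2CO3 (20 mol%), THF, 90 °C; then PPTS (cat.), PhMe, 60 °C
Reagents that add atoms: none
Why: Krische iridium-catalysed transfer-hydrogenative 2-(alkoxycarbonyl)allylation at the alcohol oxidation level, then lactonisation; the chiral allyl-iridium adds to the transient aldehyde under catalyst control and sets C6 as (R).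

Step 5
Reactants: 8 (5R)-5-[(2S)-2-{[TBDPS]oxymethyl}-4-(1,3-dioxolan-2-yl)butyl]-3-methylideneoxolan-2-one
Product: 10 (5R)-3-(bromomethyl)-5-[(2S)-2-{[TBDPS]oxymethyl}-4-(1,3-dioxolan-2-yl)butyl]furan-2(5H)-one, via dibromide 9 (not isolated)
Conditions: Br2, CH2Cl2, −20 °C; then Et3N, 0 °C
Reagents that add atoms: bromine BrBr
Why: Bromine addition to the exocyclic alkene and E2 loss of HBr (tertiary bromide together with the C7 ring hydrogen) give the conjugated endocyclic allylic bromide without touching C6.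

Step 6
Reactants: 11 3-bromobut-3-en-1-ol
Product: 12 3-bromobut-3-enal
Conditions: Dess–Martin periodinane, NaHCO3, CH2Cl2, 0 °C; used at once as a solution
Reagents that add atoms: none
Why: Dess–Martin oxidation under bicarbonate buffer gives the labile β,γ-unsaturated aldehyde without base-induced conjugation.

Step 7
Reactants: 10 (5R)-3-(bromomethyl)-5-[(2S)-2-{[TBDPS]oxymethyl}-4-(1,3-dioxolan-2-yl)butyl]furan-2(5H)-one; 12 3-bromobut-3-enal
Product: 13 (4R,5R)-4-[(1S)-3-bromo-1-hydroxybut-3-en-1-yl]-5-[(2S)-2-{[TBDPS]oxymethyl}-4-(1,3-dioxolan-2-yl)butyl]-3-methylideneoxolan-2-one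
Conditions: Zn dust, THF/sat. aq. NH4Cl, 0 °C
Reagents that add atoms: none
Why: Zinc Barbier allylation through a chair Zimmerman–Traxler transition state: the allylzinc bonds through C7 anti to the C6 side chain (6,7-trans lactone), and its ring-locked geometry (C6 trans to CH2Zn) gives the anti carbinol (8S), the C8 epimer that step 8 inverts.

Step 8
Reactants: 13 (4R,5R)-4-[(1S)-3-bromo-1-hydroxybut-3-en-1-yl]-5-[(2S)-2-{[TBDPS]oxymethyl}-4-(1,3-dioxolan-2-yl)butyl]-3-methylideneoxolan-2-one; 14 methacrylic acid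
Product: 15 (1R)-3-bromo-1-{(2R,3S)-2-[(2S)-2-{[TBDPS]oxymethyl}-4-(1,3-dioxolan-2-yl)butyl]-4-methylidene-5-oxooxolan-3-yl}but-3-en-1-yl 2-methylprop-2-enoate
Conditions: PPh3, DIAD, THF/PhMe, 0 °C to rt
Reagents that add atoms: none
Why: Mitsunobu esterification, in which methacrylate displaces the C8 alkoxyphosphonium by SN2, so a single C–O bond formation inverts C8 to (8R) and installs the ester.

Step 9
Reactants: 15 the dioxolane methacrylate from step 8
Product: 16 (1R)-3-bromo-1-{(2R,3S)-2-[(2S)-2-{[TBDPS]oxymethyl}-5-oxopentyl]-4-methylidene-5-oxooxolan-3-yl}but-3-en-1-yl 2-methylprop-2-enoate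
Conditions: PPTS, acetone/H2O (10:1), 55 °C
Reagents that add atoms: water O
Why: Acid-catalysed acetal hydrolysis releases the C1 aldehyde while the silyl ether, both esters and the alkenyl bromide stay intact.

Step 10
Reactants: 16 the bromo aldehyde from step 9
Product: 17 (4S,6R,7S,8R)-15-[TBDPS]oxy-1-hydroxy-8-methacryloyloxygermacra-10(14),11(13)-dien-12,6-olide as a mixture of C1 epimers
Conditions: CrCl2 (8 equiv), NiCl2 (2 mol%), DMSO, 0.003 M, slow addition, rt
Reagents that add atoms: none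
Why: Nozaki–Hiyama–Kishi reaction, in which nickel inserts into the alkenyl bromide and the derived alkenylchromium adds only to the aldehyde, closes the ten-membered ring; the C1 configuration does not matter because both epimers converge in step 11.

Step 11
Reactants: 17 the macrocyclic allylic alcohol from step 10 (both C1 epimers)
Product: 18 (4S,6R,7S,8R)-15-[TBDPS]oxy-14-hydroxy-8-methacryloyloxygermacra-1(10),11(13)-dien-12,6-olide with ring-cis C1=C10 (C2 cis to C9, CIP E)
Conditions: Ph3SiOReO3 (5 mol%), Et2O, 0.01 M, −20 to 0 °C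
Reagents that add atoms: none
Why: Proposed new method: a stereoconvergent 1,3-hydroxyl transposition of a medium-ring 2-methylidenecycloalkanol, in which the C1 perrhenate ester of either epimer shifts oxygen to C14 through a chair [3,3] transition state with C2 pseudo-equatorial (hence C2 cis to C9), and reversibility drains the mixture to the endocyclic trisubstituted olefin that relieves transannular strain and carries an unhindered primary alcohol, so the step forms the C14–O bond and fixes the olefin geometry that ring-closing metathesis cannot deliver; the closest known reaction type is the oxo-rhenium (Ph3SiOReO3 or Re2O7) catalysed 1,3-transposition of acyclic allylic alcohols, which has not been shown to set a ring-olefin geometry in exocyclic-methylene medium rings.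

Step 12
Reactants: 18 the 15-O-TBDPS ether from step 11
Product: 19 target, (4S,6R,7S,8R)-14,15-dihydroxy-8-methacryloyloxygermacra-1(10),11(13)-dien-12,6-olide with ring-cis C1=C10 (CIP E)
Conditions: HF·pyridine, pyridine/THF, 0 °C to rt
Reagents that add atoms: none
Why: Fluoride-mediated Si–O cleavage under buffered acidic conditions frees the C15 hydroxyl without base, so there is no conjugate addition to the acrylates and no acyl migration.

**Compound list**

1 | 4-(hydroxymethyl)cyclohexan-1-one | O=C1CCC(CO)CC1 | starting material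
2 | 4-{[TBDPS]oxymethyl}cyclohexan-1-one | O=C1CCC(CO[Si](C(C)(C)C)(c2ccccc2)c3ccccc3)CC1 | intermediate
3 | (5S)-5-{[TBDPS]oxymethyl}oxepan-2-one | O=C1CC[C@H](CO[Si](C(C)(C)C)(c2ccccc2)c3ccccc3)CCO1 | intermediate
4 | (2RS,5S)-5-{[TBDPS]oxymethyl}oxepan-2-ol (lactol, in equilibrium with the open hydroxy aldehyde) | OC1CC[C@H](CO[Si](C(C)(C)C)(c2ccccc2)c3ccccc3)CCO1 | intermediate
5 | (3S)-3-{[TBDPS]oxymethyl}-5-(1,3-dioxolan-2-yl)pentan-1-ol | OCC[C@@H](CO[Si](C(C)(C)C)(c1ccccc1)c2ccccc2)CCC3OCCO3 | intermediate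
6 | methyl 2-(acetoxymethyl)prop-2-enoate | C=C(COC(C)=O)C(=O)OC | starting material
7 | methyl (4R,6S)-6-{[TBDPS]oxymethyl}-8-(1,3-dioxolan-2-yl)-4-hydroxy-2-methylideneoctanoate | COC(=O)C(=C)C[C@H](O)C[C@@H](CO[Si](C(C)(C)C)(c1ccccc1)c2ccccc2)CCC3OCCO3 | intermediate
8 | (5R)-5-[(2S)-2-{[TBDPS]oxymethyl}-4-(1,3-dioxolan-2-yl)butyl]-3-methylideneoxolan-2-one | O1CCOC1CC[C@H](CO[Si](C(C)(C)C)(c2ccccc2)c3ccccc3)C[C@H]4OC(=O)C(=C)C4 | intermediate
9 | (5R)-3-bromo-3-(bromomethyl)-5-[(2S)-2-{[TBDPS]oxymethyl}-4-(1,3-dioxolan-2-yl)butyl]oxolan-2-one (C3 epimers) | O1CCOC1CC[C@H](CO[Si](C(C)(C)C)(c2ccccc2)c3ccccc3)C[C@H]4OC(=O)C(Br)(CBr)C4 | intermediate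
10 | (5R)-3-(bromomethyl)-5-[(2S)-2-{[TBDPS]oxymethyl}-4-(1,3-dioxolan-2-yl)butyl]furan-2(5H)-one | O1CCOC1CC[C@H](CO[Si](C(C)(C)C)(c2ccccc2)c3ccccc3)C[C@H]4OC(=O)C(CBr)=C4 | intermediate
11 | 3-bromobut-3-en-1-ol | OCCC(Br)=C | starting material
12 | 3-bromobut-3-enal | O=CCC(Br)=C | intermediate
13 | (4R,5R)-4-[(1S)-3-bromo-1-hydroxybut-3-en-1-yl]-5-[(2S)-2-{[TBDPS]oxymethyl}-4-(1,3-dioxolan-2-yl)butyl]-3-methylideneoxolan-2-one | O1CCOC1CC[C@H](CO[Si](C(C)(C)C)(c2ccccc2)c3ccccc3)C[C@H]4OC(=O)C(=C)[C@@H]4[C@@H](O)CC(Br)=C | intermediate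
14 | methacrylic acid | CC(=C)C(=O)O | starting material
15 | (1R)-3-bromo-1-{(2R,3S)-2-[(2S)-2-{[TBDPS]oxymethyl}-4-(1,3-dioxolan-2-yl)butyl]-4-methylidene-5-oxooxolan-3-yl}but-3-en-1-yl 2-methylprop-2-enoate | O1CCOC1CC[C@H](CO[Si](C(C)(C)C)(c2ccccc2)c3ccccc3)C[C@H]4OC(=O)C(=C)[C@@H]4[C@H](OC(=O)C(C)=C)CC(Br)=C | intermediate
16 | (1R)-3-bromo-1-{(2R,3S)-2-[(2S)-2-{[TBDPS]oxymethyl}-5-oxopentyl]-4-methylidene-5-oxooxolan-3-yl}but-3-en-1-yl 2-methylprop-2-enoate | O=CCC[C@H](CO[Si](C(C)(C)C)(c2ccccc2)c3ccccc3)C[C@H]4OC(=O)C(=C)[C@@H]4[C@H](OC(=O)C(C)=C)CC(Br)=C | intermediate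
17 | (4S,6R,7S,8R)-15-[TBDPS]oxy-1-hydroxy-8-methacryloyloxygermacra-10(14),11(13)-dien-12,6-olide (C1 epimers) | C=C(C)C(=O)O[C@@H]1CC(=C)C(O)CC[C@H](CO[Si](C(C)(C)C)(c3ccccc3)c4ccccc4)C[C@H]2OC(=O)C(=C)[C@H]12 | intermediate
18 | (4S,6R,7S,8R)-15-[TBDPS]oxy-14-hydroxy-8-methacryloyloxygermacra-1(10),11(13)-dien-12,6-olide, ring-cis C1=C10 | C=C(C)C(=O)O[C@@H]1C/C(CO)=C\CC[C@H](CO[Si](C(C)(C)C)(c3ccccc3)c4ccccc4)C[C@H]2OC(=O)C(=C)[C@H]12 | intermediate
19 | (4S,6R,7S,8R)-14,15-dihydroxy-8-methacryloyloxygermacra-1(10),11(13)-dien-12,6-olide, ring-cis C1=C10 | C=C(C)C(=O)O[C@@H]1C/C(CO)=C\CC[C@H](CO)C[C@H]2OC(=O)C(=C)[C@H]12 | target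

**Step count**
Total: 12 steps. Longest linear sequence: 11 steps (steps 1–5 and 7–12; step 6 is a one-step side branch).

**Three steps most likely to fail**

Step 11 (the proposed new transposition). The risks are an unfavourable equilibrium, some ring-trans olefin, or ether dimers from the primary allylic alcohol. The fallback uses known chemistry and sets out from 17. Thionyl chloride in Et2O at 0 °C gives, by SNi′ rearrangement of the chlorosulfite, the ring-cis primary allylic chloride F7. CsO2CH in DMF displaces the chloride by SN2 to give the allylic formate F8. KHCO3 in MeOH at 0 °C removes the formyl group without touching the methacrylate, and the sequence comes back to the route at 18.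

Step 10 (Nozaki–Hiyama–Kishi closure of a ten-membered ring). The risks are ring strain, reduction of the alkenyl bromide without C–C bond formation, and oligomers. The fallback closes the same bond by cross-coupling and introduces the C1 oxygen afterwards; it sets out from 16. Luche reduction (NaBH4, CeCl3·7H2O, MeOH, −40 °C) gives the primary alcohol F3, and I2/PPh3/imidazole gives the primary iodide F4. Zn dust with LiCl in THF inserts to give the alkylzinc iodide F5, which cyclises by intramolecular Negishi coupling (Pd(PPh3)4, THF, 0.005 M, 50 °C) onto the alkenyl bromide. This gives the 10(14)-methylidene macrocycle F6, which has no oxygen at C1. SeO2 (cat.)/t-BuOOH allylic hydroxylation then oxidises C1 (C9 is deactivated by the neighbouring ester), and the sequence comes back at 17.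

Step 8 (Mitsunobu inversion at a β-branched secondary alcohol). The risks are elimination towards the C7=C8 diene and incomplete inversion. The fallback sets the C8 configuration in the C–C bond formation instead, so no inversion is needed; it sets out from 10. Bu3SnCl and Zn dust in THF/aq. NH4Cl convert the bromide into the allylstannane F1. BF3·OEt2-promoted addition of F1 to aldehyde 12 at −78 °C goes through an open antiperiplanar transition state, which is syn-selective, and gives the (8R) alcohol F2 directly. Acylation of F2 with methacrylic anhydride, DMAP and Et3N comes back to the route at 15.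

**Further compounds**

F1 | step 8 | (5R)-5-[(2S)-2-{[TBDPS]oxymethyl}-4-(1,3-dioxolan-2-yl)butyl]-3-[(tributylstannyl)methyl]furan-2(5H)-one | O1CCOC1CC[C@H](CO[Si](C(C)(C)C)(c2ccccc2)c3ccccc3)C[C@H]4OC(=O)C(C[Sn](CCCC)(CCCC)CCCC)=C4
F2 | step 8 | (4R,5R)-4-[(1R)-3-bromo-1-hydroxybut-3-en-1-yl]-5-[(2S)-2-{[TBDPS]oxymethyl}-4-(1,3-dioxolan-2-yl)butyl]-3-methylideneoxolan-2-one (C8 epimer of 13) | O1CCOC1CC[C@H](CO[Si](C(C)(C)C)(c2ccccc2)c3ccccc3)C[C@H]4OC(=O)C(=C)[C@@H]4[C@H](O)CC(Br)=C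
F3 | step 10 | (1R)-3-bromo-1-{(2R,3S)-2-[(2S)-2-{[TBDPS]oxymethyl}-5-hydroxypentyl]-4-methylidene-5-oxooxolan-3-yl}but-3-en-1-yl 2-methylprop-2-enoate | OCCC[C@H](CO[Si](C(C)(C)C)(c2ccccc2)c3ccccc3)C[C@H]4OC(=O)C(=C)[C@@H]4[C@H](OC(=O)C(C)=C)CC(Br)=C
F4 | step 10 | (1R)-3-bromo-1-{(2R,3S)-2-[(2S)-2-{[TBDPS]oxymethyl}-5-iodopentyl]-4-methylidene-5-oxooxolan-3-yl}but-3-en-1-yl 2-methylprop-2-enoate | ICCC[C@H](CO[Si](C(C)(C)C)(c2ccccc2)c3ccccc3)C[C@H]4OC(=O)C(=C)[C@@H]4[C@H](OC(=O)C(C)=C)CC(Br)=C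
F5 | step 10 | alkylzinc iodide of F4 (C1–ZnI, all stereocentres as in F4) | I[Zn]CCC[C@H](CO[Si](C(C)(C)C)(c2ccccc2)c3ccccc3)C[C@H]4OC(=O)C(=C)[C@@H]4[C@H](OC(=O)C(C)=C)CC(Br)=C
F6 | step 10 | (4S,6R,7S,8R)-15-[TBDPS]oxy-8-methacryloyloxygermacra-10(14),11(13)-dien-12,6-olide | C=C(C)C(=O)O[C@@H]1CC(=C)CCC[C@H](CO[Si](C(C)(C)C)(c3ccccc3)c4ccccc4)C[C@H]2OC(=O)C(=C)[C@H]12
F7 | step 11 | (4S,6R,7S,8R)-14-chloro-15-[TBDPS]oxy-8-methacryloyloxygermacra-1(10),11(13)-dien-12,6-olide, ring-cis C1=C10 | C=C(C)C(=O)O[C@@H]1C/C(CCl)=C\CC[C@H](CO[Si](C(C)(C)C)(c3ccccc3)c4ccccc4)C[C@H]2OC(=O)C(=C)[C@H]12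
F8 | step 11 | (4S,6R,7S,8R)-14-formyloxy-15-[TBDPS]oxy-8-methacryloyloxygermacra-1(10),11(13)-dien-12,6-olide, ring-cis C1=C10 | C=C(C)C(=O)O[C@@H]1C/C(COC=O)=C\CC[C@H](CO[Si](C(C)(C)C)(c3ccccc3)c4ccccc4)C[C@H]2OC(=O)C(=C)[C@H]12
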